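**Strategy.** Rings A (pyranone) and B (its fused ketal ring) are assembled first; the carbocyclic core is then closed in one operation by a rhodium-catalysed allenic Pauson–Khand (2+2+1) reaction of an acyclic allenyne hanging from ring B. With the seven-membered ring C labelled Ca (hemiketal carbon), Cb (CHOH), Cc (C=O), Cd (C–OH), Ce, Cf (CHMe), Cg, the step exploits ring D, a 5,5-dimethylcyclopentenone fused across Cd–Ce: the alkyne on Cf supplies CH=Ce, the 1,1-dimethylallene on Cb supplies Cc=Cd–CMe2 and CO the ketone, so rings C and D form together. The precursor is the ring-A/B methyl ketal with a but-3-yn-2-yl arm on Cg and a silyloxy-allenyl arm on Ca; Cc=Cd later becomes the ketol.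

Key step: step 10

Assumption 1: 4-hydroxy-5,6-dimethyl-2H-pyran-2-one and racemic 3-methoxybut-1-yne are taken as catalogue chemicals (the ether is otherwise one O-methylation from but-3-yn-2-ol).
Assumption 2: the hemiketal carbon Ca is configurationally mobile, and its configuration in the target (OH axial on ring B, rings B/C trans-fused) is taken to be the equilibrium one.

Step 1
Reactants: 1 4-hydroxy-5,6-dimethyl-2H-pyran-2-one; 2 Meldrum's acid; 3 formaldehyde (as paraformaldehyde)
Product: 4 ring-A/B enol lactone (7,8-dimethyl-3,4-dihydro-2H,5H-pyrano[4,3-b]pyran-2,5-dione)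
Conditions: L-proline (10 mol%), MeCN, 25 → 70 °C (2 and 3 premixed, 1 added last)
Reagents that add atoms: none
Why: A Knoevenagel/Michael/lactonisation domino (methylene Meldrum's acid from 2 and 3 is attacked by the nucleophilic C3 of the pyranone, and the enol oxygen then acylates itself on a Meldrum's carbonyl with loss of acetone and CO2) closes ring B as a lactone whose carbonyl carbon becomes Ca and whose α-CH2 becomes Cg, with no stereocentre formed.

Step 2
Reactants: 4 ring-A/B enol lactone; 5 (S)-4-benzyloxazolidin-2-one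
Product: 7 silyl-protected acyl oxazolidinone, via lithium pyranolate of the ring-opened imide 6 (not isolated)
Conditions: 5, n-BuLi, THF, −78 °C; then 4, −78 → 0 °C; then TIPSCl, 0 → 25 °C
Reagents that add atoms: triisopropylsilyl chloride, CC(C)[Si](Cl)(C(C)C)C(C)C
Why: The enol lactone is a vinylogous anhydride, so N-acylation of the lithiated oxazolidinone (standard auxiliary acylation by an activated ester) is irreversible because the released pyranone oxide is a far weaker base, and silylating that oxide in the same flask masks it for the enolate chemistry of step 3.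

Step 3
Reactants: 7 silyl-protected acyl oxazolidinone; 8 3-methoxybut-1-yne (racemic); 9 dicobalt octacarbonyl Co2(CO)8
Product: 12 silyl-protected alkynyl imide, via cobalt complex of the propargyl ether 10 (not isolated), via cobalt-complexed alkylation product 11 (not isolated)
Conditions: a) 8, Co2(CO)8, CH2Cl2, 25 °C; b) 7, Bu2BOTf, iPr2NEt, CH2Cl2, −78 → 0 °C, then the solution of 10 and further Bu2BOTf, −78 → 0 °C; c) Me3NO, CH2Cl2/THF, 25 °C
Reagents that add atoms: none
Why: Nicholas reaction of a chiral boron enolate, in which the chelated Z-enolate is attacked on the face remote from the benzyl group by the Co2(CO)6-stabilised propargyl cation (configurationally mobile, so the racemic ether converges) through an open, syn-selective transition state that sets Cg (R) and Cf (R) in one event, after which amine-oxide demetalation frees the alkyne.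

Step 4
Reactants: 12 silyl-protected alkynyl imide
Product: 13 (2R,3R)-alkynyl acid with free pyranone hydroxyl
Conditions: LiOH, H2O2, THF/H2O, 0 °C; Na2SO3; then HCl to pH 3
Reagents that add atoms: hydrogen peroxide (as LiOOH), OO
Why: Lithium hydroperoxide cleaves the exocyclic imide carbonyl selectively without epimerising Cg (standard auxiliary removal), and the same basic peroxide hydrolyses the silyl vinylogous ester.

Step 5
Reactants: 13 alkynyl acid; 14 N,O-dimethylhydroxylamine hydrochloride
Product: 15 Weinreb amide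
Conditions: EDC·HCl, N-methylmorpholine, CH2Cl2, −10 → 10 °C
Reagents that add atoms: none
Why: Carbodiimide amidation to the Weinreb amide (it may pass through the transient ring-B enol lactone, which the amine opens to the same product), run cold with a weak base to avoid epimerisation of Cg.

Step 6
Reactants: 15 Weinreb amide; 16 2-methylprop-1-enylmagnesium bromide
Product: 18 ring-B methyl ketal, via open-chain enone 17 (not isolated)
Conditions: 16 (3.5 equiv), THF, −20 → 0 °C; then HCl in MeOH, HC(OMe)3, 0 → 25 °C
Reagents that add atoms: methanol, CO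
Why: Weinreb ketone synthesis (the chelated tetrahedral intermediate stops at mono-addition while ring A is shielded as its magnesium pyranolate) followed by acid-catalysed hemiketalisation and methanol exchange, which closes ring B under thermodynamic control with OMe axial (anomeric effect) and both carbon substituents equatorial, that is Ca (S) relative to Cg.

Step 7
Reactants: 18 ring-B methyl ketal
Product: 19 ketal aldehyde
Conditions: OsO4 (2 mol%), NaIO4, 2,6-lutidine, dioxane/H2O, 25 °C
Reagents that add atoms: osmium tetroxide (catalytic), O=[Os](=O)(=O)=O; sodium periodate (terminal oxidant), [Na+].[O-]I(=O)(=O)=O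
Why: Lemieux–Johnson cleavage takes only the electron-rich trisubstituted alkene (the alkyne and the electron-poor pyranone are inert to OsO4) and unveils the aldehyde carbon that becomes Cb.

Step 8
Reactants: 19 ketal aldehyde; 20 3-methylbuta-1,2-diene
Product: 22 allenyl carbinol, via 3-methylbuta-1,2-dienyllithium 21 (not isolated)
Conditions: 20, n-BuLi, THF, −78 → −40 °C; then 19, Et2O/THF, −90 °C; AcOH quench
Reagents that add atoms: none
Why: 1,2-Addition of an allenic organolithium (1,1-dimethylallene is lithiated at its CH2 terminus and reacts there because γ-attack would build a quaternary centre) under chelation control, with lithium bridging the formyl and methoxy oxygens (Cram chelate) and the nucleophile entering past the ring oxygen and away from Cg, the face also predicted by the Felkin–Anh model with the C–O(pyranone) bond anti, sets Cb (R).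

Step 9
Reactants: 22 allenyl carbinol
Product: 23 triethylsilyl-protected allenyne
Conditions: TESOTf, 2,6-lutidine, CH2Cl2, −78 → 0 °C
Reagents that add atoms: triethylsilyl trifluoromethanesulfonate, CC[Si](CC)(CC)OS(=O)(=O)C(F)(F)F
Why: Silylation of the hindered secondary alcohol with a silyl triflate gives the ether that keeps Cb–OH out of the oxidation in step 12 and serves as the stereodirecting group in step 11.

Step 10
Reactants: 23 triethylsilyl-protected allenyne
Product: 24 tetracyclic dienone (rings A–D)
Conditions: [Rh(CO)2Cl]2 (5 mol%), CO (1 atm), toluene, 90 °C, 0.01 M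
Reagents that add atoms: carbon monoxide, [C-]#[O+]
Why: Monovalent rhodium couples the alkyne with the distal Cd=CMe2 π-bond of the allene by oxidative cyclisation to a rhodacyclopentene (new Ce–Cd bond), CO inserts, and reductive elimination forms the CH–C(=O)–CMe2 unit of a 4-alkylidene-5,5-dimethylcyclopent-2-enone; the closest known reaction type is the rhodium-catalysed allenic Pauson–Khand reaction, a (2+2+1) cycloaddition that gives bicyclo[5.3.0]decadienones from allenynes with a four-atom tether. Ring C closes as a seven-membered carbocycle through the Ce–Cd bond across the tether Cf–Cg–Ca–Cb, and ring D closes in the same catalytic event by carbonyl insertion and C–C reductive elimination, so no ring is formed afterwards. No stereocentre is created (Cd stays sp2 in the Cc=Cd alkene) and Ca, Cb, Cf and Cg are carried through unchanged. The step needs the distal rather than the proximal allene π-bond, which this catalyst selects irrespective of allene substitution, and carbonylation rather than β-hydride loss from the CMe2–rhodium intermediate (ene-type cycloisomerisation), which the CO atmosphere favours. Ring B holds the two arms equatorial and gauche on Ca and Cg and the fully substituted Ca compresses the tether, so ring C can close trans-fused to ring B at high dilution.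

Step 11
Reactants: 24 tetracyclic dienone
Product: 25 Cc,Cd-cis-diol
Conditions: OsO4 (10 mol%), NMO, acetone/H2O, 25 °C
Reagents that add atoms: osmium tetroxide (catalytic), O=[Os](=O)(=O)=O; N-methylmorpholine N-oxide (terminal oxidant), C[N+]1([O-])CCOCC1; water, O
Why: Catalytic osmylation (syn-dihydroxylation) takes the most electron-rich alkene, the γ,δ-bond Cc=Cd of the dienone, on the face anti to the axial allylic silyloxy group on Cb (the usual anti rule for allylic ethers), which places the new tertiary hydroxyl on Cd (R) cis to the Ca oxygen and trans to Cb–O.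

Step 12
Reactants: 25 Cc,Cd-cis-diol
Product: 26 protected ketol
Conditions: IBX, DMSO, 25 °C
Reagents that add atoms: none
Why: IBX oxidises the secondary Cc–OH to the ketone without cleaving the 1,2-diol and cannot touch the tertiary Cd–OH, giving the Cc(=O)–Cd(OH) ketol under neutral conditions that spare the configuration at Cb.

Step 13
Reactants: 26 protected ketol
Product: 27 CNP0525404.1
Conditions: 1 M HCl (aq), THF, 25 °C
Reagents that add atoms: water, O
Why: Aqueous acid removes the triethylsilyl group and exchanges the anomeric methoxy group for hydroxyl through the ring-B oxocarbenium ion (ring B stays closed), the hemiketal settling in the anomerically favoured axial-OH, trans-fused arrangement, Ca (S).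

**Compound list**

1 | 4-hydroxy-5,6-dimethyl-2H-pyran-2-one | Cc1oc(=O)cc(O)c1C | starting material
2 | Meldrum's acid (2,2-dimethyl-1,3-dioxane-4,6-dione) | CC1(C)OC(=O)CC(=O)O1 | starting material
3 | formaldehyde (used as paraformaldehyde) | C=O | starting material
4 | 7,8-dimethyl-3,4-dihydro-2H,5H-pyrano[4,3-b]pyran-2,5-dione | Cc1oc(=O)c2c(c1C)OC(=O)CC2 | intermediate
5 | (S)-4-benzyloxazolidin-2-one | O=C1N[C@@H](Cc2ccccc2)CO1 | starting material
6 | lithium 3-{3-[(4S)-4-benzyl-2-oxooxazolidin-3-yl]-3-oxopropyl}-5,6-dimethyl-2-oxo-2H-pyran-4-olate | Cc1oc(=O)c(CCC(=O)N2[C@@H](Cc3ccccc3)COC2=O)c([O-])c1C.[Li+] | intermediate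
7 | (4S)-4-benzyl-3-{3-[5,6-dimethyl-2-oxo-4-(triisopropylsilyloxy)-2H-pyran-3-yl]propanoyl}oxazolidin-2-one | Cc1oc(=O)c(CCC(=O)N2[C@@H](Cc3ccccc3)COC2=O)c(O[Si](C(C)C)(C(C)C)C(C)C)c1C | intermediate
8 | 3-methoxybut-1-yne (racemic) | C#CC(C)OC | starting material
9 | dicobalt octacarbonyl Co2(CO)8 | O=C=[Co](=C=O)(=C=O)(=C=O)[Co](=C=O)(=C=O)(=C=O)=C=O | starting material
10 | hexacarbonyl[μ-(3-methoxybut-1-yne)]dicobalt, the Co2(CO)6 complex of 8 | COC(C)C12[CH]3[Co]1(=C=O)(=C=O)(=C=O)[Co]23(=C=O)(=C=O)=C=O | intermediate
11 | Co2(CO)6 complex (at the alkyne) of 12 | [CH]12[Co]3(=C=O)(=C=O)(=C=O)[Co]1(=C=O)(=C=O)(=C=O)C23[C@H](C)[C@H](C(=O)N1[C@@H](Cc4ccccc4)COC1=O)Cc1c(O[Si](C(C)C)(C(C)C)C(C)C)c(C)c(C)oc1=O | intermediate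
12 | (4S)-4-benzyl-3-[(2R,3R)-2-{[5,6-dimethyl-2-oxo-4-(triisopropylsilyloxy)-2H-pyran-3-yl]methyl}-3-methylpent-4-ynoyl]oxazolidin-2-one | C#C[C@H](C)[C@H](C(=O)N1[C@@H](Cc2ccccc2)COC1=O)Cc1c(O[Si](C(C)C)(C(C)C)C(C)C)c(C)c(C)oc1=O | intermediate
13 | (2R,3R)-2-[(4-hydroxy-5,6-dimethyl-2-oxo-2H-pyran-3-yl)methyl]-3-methylpent-4-ynoic acid | C#C[C@H](C)[C@H](C(=O)O)Cc1c(O)c(C)c(C)oc1=O | intermediate
14 | N,O-dimethylhydroxylamine hydrochloride | CNOC.Cl | starting material
15 | (2R,3R)-2-[(4-hydroxy-5,6-dimethyl-2-oxo-2H-pyran-3-yl)methyl]-N-methoxy-N,3-dimethylpent-4-ynamide | C#C[C@H](C)[C@H](C(=O)N(C)OC)Cc1c(O)c(C)c(C)oc1=O | intermediate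
16 | 2-methylprop-1-enylmagnesium bromide | CC(C)=C[Mg]Br | starting material
17 | (5R,6R)-5-[(4-hydroxy-5,6-dimethyl-2-oxo-2H-pyran-3-yl)methyl]-2,6-dimethyloct-2-en-7-yn-4-one (open-chain keto form) | C#C[C@H](C)[C@H](C(=O)C=C(C)C)Cc1c(O)c(C)c(C)oc1=O | intermediate
18 | (2S,3R)-3-[(2R)-but-3-yn-2-yl]-2-methoxy-7,8-dimethyl-2-(2-methylprop-1-en-1-yl)-3,4-dihydro-2H,5H-pyrano[4,3-b]pyran-5-one | Cc1oc(=O)c2c(c1C)O[C@](OC)(C=C(C)C)[C@@H]([C@@H](C)C#C)C2 | intermediate
19 | (2S,3R)-3-[(2R)-but-3-yn-2-yl]-2-methoxy-7,8-dimethyl-5-oxo-3,4-dihydro-2H,5H-pyrano[4,3-b]pyran-2-carbaldehyde | Cc1oc(=O)c2c(c1C)O[C@](OC)(C=O)[C@@H]([C@@H](C)C#C)C2 | intermediate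
20 | 3-methylbuta-1,2-diene | CC(C)=C=C | starting material
21 | 3-methylbuta-1,2-dienyllithium | CC(C)=C=C[Li] | intermediate
22 | (2S,3R)-3-[(2R)-but-3-yn-2-yl]-2-[(1R)-1-hydroxy-4-methylpenta-2,3-dien-1-yl]-2-methoxy-7,8-dimethyl-3,4-dihydro-2H,5H-pyrano[4,3-b]pyran-5-one | Cc1oc(=O)c2c(c1C)O[C@](OC)([C@H](O)C=C=C(C)C)[C@@H]([C@@H](C)C#C)C2 | intermediate
23 | (2S,3R)-3-[(2R)-but-3-yn-2-yl]-2-methoxy-7,8-dimethyl-2-[(1R)-4-methyl-1-(triethylsilyloxy)penta-2,3-dien-1-yl]-3,4-dihydro-2H,5H-pyrano[4,3-b]pyran-5-one | Cc1oc(=O)c2c(c1C)O[C@](OC)([C@H](O[Si](CC)(CC)CC)C=C=C(C)C)[C@@H]([C@@H](C)C#C)C2 | intermediate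
24 | tetracyclic dienone: ring-B methyl ketal (Ca S), Cb–OSiEt3 (R), Cc=Cd alkene exocyclic to ring D, ring D 5,5-dimethylcyclopent-2-en-1-one, Cf (R), Cg (R) | Cc1oc(=O)c2c(c1C)O[C@]1(OC)[C@H](O[Si](CC)(CC)CC)C=C3C(=CC(=O)C3(C)C)[C@H](C)[C@H]1C2 | intermediate
25 | Cc,Cd-cis-diol of 24 (Cc R, Cd R; both hydroxyls anti to the silyloxy group) | Cc1oc(=O)c2c(c1C)O[C@]1(OC)[C@H](O[Si](CC)(CC)CC)[C@@H](O)[C@@]3(O)C(=CC(=O)C3(C)C)[C@H](C)[C@H]1C2 | intermediate
26 | Cc ketone of 25, the Ca-O-methyl, Cb-O-triethylsilyl derivative of the target | Cc1oc(=O)c2c(c1C)O[C@]1(OC)[C@H](O[Si](CC)(CC)CC)C(=O)[C@@]3(O)C(=CC(=O)C3(C)C)[C@H](C)[C@H]1C2 | intermediate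
27 | CNP0525404.1 (Ca S, Cb R, Cd R, Cf R, Cg R) | Cc1oc(=O)c2c(c1C)O[C@]1(O)[C@H](O)C(=O)[C@@]3(O)C(=CC(=O)C3(C)C)[C@H](C)[C@H]1C2 | target

**Totals.** Total step count: 13. Longest linear sequence: 13 steps (1 → 27).

**Steps most likely to fail**

Step 10 (key step). Process at risk: before CO insertion the CMe2–rhodium intermediate can lose a β-hydrogen (ene-type cycloisomerisation to a cross-conjugated triene), and the unprotected alkyne terminus can be consumed by oligomerisation. Fallback, setting out from 23 and returning at 24: the alkyne is capped (LiN(SiMe3)2, Me3SiCl, THF, −78 °C) to give the C-trimethylsilyl allenyne F1, the substrate class on which this cyclocarbonylation is most reliable. [Rh(CO)2Cl]2 under CO then gives the α-silyl dienone F2, Bu4NF/AcOH removes both silyl groups to give the hydroxy dienone F3, and TESOTf/2,6-lutidine returns 24.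

Step 8. Process at risk: incomplete facial control (chelated and non-chelated transition states competing), which would give 22 mixed with its carbinol epimer. Fallback, setting out from the epimer mixture of 22 and returning at 22: Dess–Martin oxidation gives the allenyl ketone F4, and a reagent-controlled Corey–Bakshi–Shibata reduction ((S)-2-methyl-CBS-oxazaborolidine, catecholborane, toluene, −78 °C, the fully substituted Ca acting as the large group) returns the (R)-carbinol.

Step 11. Process at risk: slow osmylation of the hindered alkene (Cd is neopentyl-like), leaving time for oxidation elsewhere or erosion of facial control. Fallback, setting out from 24 and returning at 26: epoxidation of Cc=Cd with dimethyldioxirane (acetone, 0 °C; a small electrophilic oxidant with the same anti approach) gives the epoxide F5. DMSO with catalytic Me3SiOTf then opens the oxirane at the secondary carbon Cc and oxidises it there (Kornblum-type), giving ketol 26 with the Cd–O bond untouched.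

**Further compounds**

F1 | step 10 | C-trimethylsilyl derivative of allenyne 23 | Cc1oc(=O)c2c(c1C)O[C@](OC)([C@H](O[Si](CC)(CC)CC)C=C=C(C)C)[C@@H]([C@@H](C)C#C[Si](C)(C)C)C2
F2 | step 10 | α-trimethylsilyl derivative of dienone 24 (silyl group on the enone CH carbon of ring D) | Cc1oc(=O)c2c(c1C)O[C@]1(OC)[C@H](O[Si](CC)(CC)CC)C=C3C(=C([Si](C)(C)C)C(=O)C3(C)C)[C@H](C)[C@H]1C2
F3 | step 10 | Cb-hydroxy dienone (24 without the triethylsilyl group) | Cc1oc(=O)c2c(c1C)O[C@]1(OC)[C@H](O)C=C3C(=CC(=O)C3(C)C)[C@H](C)[C@H]1C2
F4 | step 8 | (2S,3R)-3-[(2R)-but-3-yn-2-yl]-2-methoxy-7,8-dimethyl-2-(4-methylpenta-2,3-dienoyl)-3,4-dihydro-2H,5H-pyrano[4,3-b]pyran-5-one | Cc1oc(=O)c2c(c1C)O[C@](OC)(C(=O)C=C=C(C)C)[C@@H]([C@@H](C)C#C)C2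
F5 | step 11 | Cc,Cd-epoxide of 24 (oxygen anti to the silyloxy group) | Cc1oc(=O)c2c(c1C)O[C@]1(OC)[C@H](O[Si](CC)(CC)CC)[C@H]4O[C@@]43C(=CC(=O)C3(C)C)[C@H](C)[C@H]1C2
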